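A direct plan would keep a ready-made four-membered ring and decorate it. Racemic trans-cyclobutane-1,2-dicarboxylic acid A1 would be resolved to the (1R,2R)-acid A2, both ring CH2 groups arylated with 1,2-bis(benzyloxy)-4-iodobenzene A3 by carboxylate-directed palladium C–H activation to give diaryl diacid A4, and A4 esterified twice with benzyl-protected (R)-danshensu A5 before hydrogenolysis of the decabenzyl diester A6.
- Weakest would be the twofold directed C–H arylation: two successive cis-selective methylene arylations of a free cyclobutane diacid have no close precedent, two carboxylates compete for the metal, and both aryl-bearing stereocentres and the whole route hang on it.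
- Next would be the late twofold esterification: a hindered, α-epimerisable ring diacid flanked by cis aryl groups would have to acylate a hindered secondary α-hydroxy ester twice, spending over two equivalents of the chiral alcohol on the most precious intermediate.
- Third would be the classical resolution: a whole step that adds no complexity, discards half the diacid and leaves to chance which salt crystallises.

**Plan of the new route**
- The four-membered ring is cut across C1–C4 and C2–C3. C1/C2 with their trans ester groups are a fumarate, and C3/C4 with their trans catechol rings are an (E)-stilbene. The cis relation of each aryl to the ester on the neighbouring carbon (C3-aryl to C2-ester, C4-aryl to C1-ester) is the imprint of a parallel sandwich of the two alkenes.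
- The two acyl–O bonds are cut next, so the esters to the (R)-danshensu units are made first, on fumaroyl chloride, where nothing is hindered or epimerisable.
- The only ring of the core arises in the last C–C bond-forming step, one intermolecular [2+2] photocycloaddition that makes two bonds and all four ring stereocentres. The two (R)-centres already in the fumarate make its faces diastereotopic.
- No resolution, no C–H arylation (both aryl–ring bonds arrive with the stilbene) and no acylation of a hindered ring acid remain; one hydrogenolysis ends the route.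

Key step: step 5

Assumption: sodium (R)-danshensu is bought as the single enantiomer; precedent fixes the relative configuration of step 5 but not the sense of facial induction by the two (R)-centres, so the route is written for the re-face adduct and the si-face diastereomer is taken to be separable.

Step 1
Reactants: 1 3,4-dihydroxybenzaldehyde
Product: 2 2,2-diphenyl-1,3-benzodioxole-5-carbaldehyde
Conditions: Ph2CCl2 (1.2 equiv), K2CO3 (2.5 equiv), MeCN, rt → 60 °C
Reagents that add atoms: dichlorodiphenylmethane ClC(Cl)(c1ccccc1)c1ccccc1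
Why: Twofold O-alkylation of the catechol by the gem-dichloride (cyclic ketal formation through the chlorodiphenylmethyl ether and its stabilised diarylmethyl cation) ties both phenols into one hydrogenolysable group, while the aldehyde is untouched and no stereocentre is involved.

Step 2
Reactants: 2 2,2-diphenyl-1,3-benzodioxole-5-carbaldehyde (2 equiv; two molecules are joined through their aldehyde carbons)
Product: 4 (E)-1,2-bis(2,2-diphenyl-1,3-benzodioxol-5-yl)ethene, via titanium pinacolate 3 (not isolated)
Conditions: TiCl4 (1.5 equiv per aldehyde), Zn dust (3 equiv), THF, reflux; then 2, pyridine (0.5 equiv), reflux; aq. K2CO3 work-up; crystallisation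
Reagents that add atoms: none
Why: McMurry reductive homocoupling of two molecules of 2, in which low-valent titanium gives ketyl radicals that couple to the pinacolate and then removes both oxygen atoms; stepwise C–O cleavage should give the diaryl alkene as the more stable E isomer, and a small Z content is harmless because step 5 photoequilibrates the two.

Step 3
Reactants: 5 sodium (2R)-3-(3,4-dihydroxyphenyl)-2-hydroxypropanoate (sodium danshensu)
Product: 6 benzyl (2R)-3-[3,4-bis(benzyloxy)phenyl]-2-hydroxypropanoate
Conditions: BnBr (3.3 equiv), K2CO3 (2.5 equiv), DMF, argon, rt → 40 °C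
Reagents that add atoms: benzyl bromide BrCc1ccccc1
Why: Williamson etherification of the two phenoxides and O-alkylation of the carboxylate; K2CO3 does not ionise the secondary alcohol, which stays free, and the (R)-centre is not touched.

Step 4
Reactants: 6 benzyl (2R)-3-[3,4-bis(benzyloxy)phenyl]-2-hydroxypropanoate (2.1 equiv); 7 fumaroyl chloride
Product: 9 bis{(2R)-1-(benzyloxy)-3-[3,4-bis(benzyloxy)phenyl]-1-oxopropan-2-yl} (2E)-but-2-enedioate, via fumaric monoester chloride 8 (not isolated)
Conditions: pyridine (3 equiv), DMAP (5 mol %), CH2Cl2, −10 °C → rt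
Reagents that add atoms: none
Why: Pyridine/DMAP-mediated acylation of the secondary alcohol by an unhindered diacyl chloride without α-hydrogen, so both ester bonds of the target are made before any ring exists; the carbinol C–O bond is not broken (R retained) and the E geometry is kept.

Step 5
Reactants: 4 (E)-1,2-bis(2,2-diphenyl-1,3-benzodioxol-5-yl)ethene; 9 bis{(2R)-1-(benzyloxy)-3-[3,4-bis(benzyloxy)phenyl]-1-oxopropan-2-yl} (2E)-but-2-enedioate
Product: 10 bis{(2R)-1-(benzyloxy)-3-[3,4-bis(benzyloxy)phenyl]-1-oxopropan-2-yl} (1R,2R,3R,4R)-3,4-bis(2,2-diphenyl-1,3-benzodioxol-5-yl)cyclobutane-1,2-dicarboxylate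
Conditions: 9 (0.15 M), 4 (1.3 equiv, in portions, kept ≤ 0.03 M), toluene (freeze–pump–thaw degassed), hν (medium-pressure Hg lamp, Pyrex and λ > 310 nm filter), −20 °C, argon; chromatography, then crystallisation
Reagents that add atoms: none
Why: Only 4 absorbs above 310 nm; its singlet excited state is captured by the electron-poor fumarate 9 as a sandwich singlet exciplex, which collapses by forming C1–C4 and C2–C3 suprafacially on both partners (photochemical [π2s+π2s] cycloaddition). The closest known reaction is the exciplex [2+2] photocycloaddition of trans-stilbene with dialkyl fumarates, including fumarates of chiral secondary alcohols, which is stereospecific for this cyclobutane pattern. The four-membered ring is closed intermolecularly, two σ-bonds across two C=C bonds, with no ring of the core present beforehand. C1/C2 come out trans because the E-fumarate geometry is kept and C3/C4 trans because the E-stilbene geometry is kept (the singlet path is faster than bond rotation), and each aryl is cis to the adjacent ester because the sandwich places each aryl ring over an ester carbonyl and not crossed, which excludes the all-trans isomer. The absolute sense rests on the two (R)-acyloxy centres of C2-symmetric 9, which make its faces diastereotopic and act in the same direction: addition to the face that is re at both olefinic carbons gives the (1R,2R,3R,4R) ring of 10, and addition to the si face gives its only possible companion, a diastereomer to be removed by chromatography or crystallisation, with temperature and the size of the carboxyl ester as handles on the ratio. The step needs cross- over homo-addition, secured by keeping 4 dilute and the transparent 9 concentrated, and it tolerates E/Z isomerisation of 4 because the Z form returns to E under the same light when oxygen is excluded.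

Step 6
Reactants: 10 bis{(2R)-1-(benzyloxy)-3-[3,4-bis(benzyloxy)phenyl]-1-oxopropan-2-yl} (1R,2R,3R,4R)-3,4-bis(2,2-diphenyl-1,3-benzodioxol-5-yl)cyclobutane-1,2-dicarboxylate
Product: 11 (2R,2'R)-2,2'-{[(1R,2R,3R,4R)-3,4-bis(3,4-dihydroxyphenyl)cyclobutane-1,2-dicarbonyl]bis(oxy)}bis[3-(3,4-dihydroxyphenyl)propanoic acid] (CNP0163929.1)
Conditions: H2 (1 atm), 20% Pd(OH)2/C, THF–MeOH (1:1), rt; filtration under argon; reversed-phase chromatography (H2O–MeCN, 0.1% HCO2H)
Reagents that add atoms: none
Why: Catalytic hydrogenolysis cleaves the four aryl benzyl ethers, the two benzyl esters and the two diphenylmethylene ketals at benzylic C–O bonds, while the homobenzylic acyloxy C–O bonds, the ester carbonyls and the cyclobutane are inert at 1 atm and rt, and no stereocentre takes part.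

**Compound list**

1 | 3,4-dihydroxybenzaldehyde | O=Cc1ccc(O)c(O)c1 | starting material
2 | 2,2-diphenyl-1,3-benzodioxole-5-carbaldehyde | O=Cc1ccc2OC(c3ccccc3)(c3ccccc3)Oc2c1 | intermediate
3 | titanium pinacolate: 1,2-bis(2,2-diphenyl-1,3-benzodioxol-5-yl)ethane-1,2-diolate held on titanium, drawn as the cyclic titanium diolate, other ligands on the metal omitted (dl and meso forms, configuration not defined) | [Ti]1OC(c2ccc3OC(c4ccccc4)(c4ccccc4)Oc3c2)C(c2ccc3OC(c4ccccc4)(c4ccccc4)Oc3c2)O1 | intermediate
4 | (E)-1,2-bis(2,2-diphenyl-1,3-benzodioxol-5-yl)ethene | c1cc2OC(c3ccccc3)(c3ccccc3)Oc2cc1/C=C/c1ccc2OC(c3ccccc3)(c3ccccc3)Oc2c1 | intermediate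
5 | sodium (2R)-3-(3,4-dihydroxyphenyl)-2-hydroxypropanoate | O[C@H](Cc1ccc(O)c(O)c1)C(=O)[O-].[Na+] | starting material
6 | benzyl (2R)-3-[3,4-bis(benzyloxy)phenyl]-2-hydroxypropanoate | O[C@H](Cc1ccc(OCc2ccccc2)c(OCc2ccccc2)c1)C(=O)OCc1ccccc1 | intermediate
7 | fumaroyl chloride, (2E)-but-2-enedioyl dichloride | O=C(Cl)/C=C/C(=O)Cl | starting material
8 | fumaric monoester chloride: (2R)-1-(benzyloxy)-3-[3,4-bis(benzyloxy)phenyl]-1-oxopropan-2-yl (2E)-4-chloro-4-oxobut-2-enoate | O=C(Cl)/C=C/C(=O)O[C@H](Cc1ccc(OCc2ccccc2)c(OCc2ccccc2)c1)C(=O)OCc1ccccc1 | intermediate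
9 | bis{(2R)-1-(benzyloxy)-3-[3,4-bis(benzyloxy)phenyl]-1-oxopropan-2-yl} (2E)-but-2-enedioate | O=C(/C=C/C(=O)O[C@H](Cc1ccc(OCc2ccccc2)c(OCc2ccccc2)c1)C(=O)OCc1ccccc1)O[C@H](Cc1ccc(OCc2ccccc2)c(OCc2ccccc2)c1)C(=O)OCc1ccccc1 | intermediate
10 | bis{(2R)-1-(benzyloxy)-3-[3,4-bis(benzyloxy)phenyl]-1-oxopropan-2-yl} (1R,2R,3R,4R)-3,4-bis(2,2-diphenyl-1,3-benzodioxol-5-yl)cyclobutane-1,2-dicarboxylate (esters trans, aryls trans, each aryl cis to the neighbouring ester) | O=C(O[C@H](Cc1ccc(OCc2ccccc2)c(OCc2ccccc2)c1)C(=O)OCc1ccccc1)[C@H]1[C@H](C(=O)O[C@H](Cc2ccc(OCc3ccccc3)c(OCc3ccccc3)c2)C(=O)OCc2ccccc2)[C@H](c2ccc3OC(c4ccccc4)(c4ccccc4)Oc3c2)[C@H]1c1ccc2OC(c3ccccc3)(c3ccccc3)Oc2c1 | intermediate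
11 | CNP0163929.1, (2R,2'R)-2,2'-{[(1R,2R,3R,4R)-3,4-bis(3,4-dihydroxyphenyl)cyclobutane-1,2-dicarbonyl]bis(oxy)}bis[3-(3,4-dihydroxyphenyl)propanoic acid] | O=C(O[C@H](Cc1ccc(O)c(O)c1)C(=O)O)[C@H]1[C@H](C(=O)O[C@H](Cc2ccc(O)c(O)c2)C(=O)O)[C@H](c2ccc(O)c(O)c2)[C@H]1c1ccc(O)c(O)c1 | target

**Step count and risks**

Total steps: 6. Longest linear sequence: 4 (steps 1, 2, 5, 6, or equally steps 3, 4, 5, 6).

Steps most likely to fail:

1. Step 5. Discrimination between the two faces of 9 may be weak or inverted. In the usual planar ester conformation each (R)-carbinol carbon holds its ArCH2 group over the re face and its CO2Bn group over the si face when the enoate is s-cis, and the reverse when it is s-trans, so the sense cannot be read from a model. Capture of excited 4 may also be too slow to compete with its E/Z isomerisation, or the exciplex of this electron-rich stilbene may decay without bond formation. The fallback keeps the cycloaddition but fixes the face with a removable terpene auxiliary that is sold as both antipodes, and attaches the side chains afterwards. It sets out from 7 and 4. Acylation of borneol (2 equiv, the one enantiomer that delivers the (1R,2R,3R,4R) ring) with 7 (pyridine, CH2Cl2) should give dibornyl fumarate F1. Irradiation of F1 with 4 under the conditions of step 5 should give the bornyl cycloadduct F2, for which high facial selection is on record in the parent stilbene series. LiOH in aqueous THF, then 1 M HCl, should free the ring diacid F3, which is esterified twice with 6 (2.3 equiv; DCC, DMAP, CH2Cl2, 0 °C → rt) to come back to the route at 10. The price is the late twofold acylation that the main route avoids.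

2. Step 6. Hydrogenolysis of the two diphenylmethylene ketals may stall after the benzyl groups are gone, and the octaphenol may oxidise in air during prolonged reaction and isolation. The fallback separates the two cleavage modes and sets out from 10. H2 with 10% Pd/C in THF–MeOH is stopped once the six faster-cleaving benzyl groups are gone and should give the bis-ketal diacid F4. TFA–H2O (9:1), 0 °C → rt, under argon then hydrolyses the ketals (benzophenone is extracted) and the route is rejoined at 11.

3. Step 2. The coupling may stop at the pinacol stage, the Lewis-acidic titanium and zinc chlorides may open the ketal, or a poorly crystallising E/Z mixture may result. The fallback builds the central double bond by metathesis and sets out from 2. Wittig methylenation (Ph3PCH3Br, KOtBu, THF, 0 °C) should give 5-ethenyl-2,2-diphenyl-1,3-benzodioxole F5. Homometathesis of two molecules of F5 with the second-generation Grubbs catalyst RuCl2(=CHPh)(PCy3)(H2IMes) (2 mol %, CH2Cl2, 40 °C, argon sweep) should give the E-stilbene and the route is rejoined at 4.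

**Further compounds**

F1 | step 5 | dibornyl fumarate, bis(endo-1,7,7-trimethylbicyclo[2.2.1]heptan-2-yl) (2E)-but-2-enedioate (one enantiomer; bornyl groups drawn without their configuration here and in F2) | O=C(/C=C/C(=O)OC1CC2CCC1(C)C2(C)C)OC1CC2CCC1(C)C2(C)C
F2 | step 5 | bis(endo-1,7,7-trimethylbicyclo[2.2.1]heptan-2-yl) (1R,2R,3R,4R)-3,4-bis(2,2-diphenyl-1,3-benzodioxol-5-yl)cyclobutane-1,2-dicarboxylate | O=C(OC1CC2CCC1(C)C2(C)C)[C@H]1[C@H](C(=O)OC2CC3CCC2(C)C3(C)C)[C@H](c2ccc3OC(c4ccccc4)(c4ccccc4)Oc3c2)[C@H]1c1ccc2OC(c3ccccc3)(c3ccccc3)Oc2c1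
F3 | step 5 | (1R,2R,3R,4R)-3,4-bis(2,2-diphenyl-1,3-benzodioxol-5-yl)cyclobutane-1,2-dicarboxylic acid | O=C(O)[C@H]1[C@H](C(=O)O)[C@H](c2ccc3OC(c4ccccc4)(c4ccccc4)Oc3c2)[C@H]1c1ccc2OC(c3ccccc3)(c3ccccc3)Oc2c1
F4 | step 6 | (2R,2'R)-2,2'-{[(1R,2R,3R,4R)-3,4-bis(2,2-diphenyl-1,3-benzodioxol-5-yl)cyclobutane-1,2-dicarbonyl]bis(oxy)}bis[3-(3,4-dihydroxyphenyl)propanoic acid] | O=C(O[C@H](Cc1ccc(O)c(O)c1)C(=O)O)[C@H]1[C@H](C(=O)O[C@H](Cc2ccc(O)c(O)c2)C(=O)O)[C@H](c2ccc3OC(c4ccccc4)(c4ccccc4)Oc3c2)[C@H]1c1ccc2OC(c3ccccc3)(c3ccccc3)Oc2c1
F5 | step 2 | 5-ethenyl-2,2-diphenyl-1,3-benzodioxole | C=Cc1ccc2OC(c3ccccc3)(c3ccccc3)Oc2c1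
A1 | direct plan | rac-trans-cyclobutane-1,2-dicarboxylic acid (both enantiomers) | O=C(O)[C@H]1[C@H](C(=O)O)CC1.O=C(O)[C@@H]1[C@@H](C(=O)O)CC1
A2 | direct plan | (1R,2R)-cyclobutane-1,2-dicarboxylic acid | O=C(O)[C@H]1[C@H](C(=O)O)CC1
A3 | direct plan | 1,2-bis(benzyloxy)-4-iodobenzene | Ic1ccc(OCc2ccccc2)c(OCc2ccccc2)c1
A4 | direct plan | (1R,2R,3R,4R)-3,4-bis[3,4-bis(benzyloxy)phenyl]cyclobutane-1,2-dicarboxylic acid | O=C(O)[C@H]1[C@H](C(=O)O)[C@H](c2ccc(OCc3ccccc3)c(OCc3ccccc3)c2)[C@H]1c1ccc(OCc2ccccc2)c(OCc2ccccc2)c1
A5 | direct plan | benzyl (2R)-3-[3,4-bis(benzyloxy)phenyl]-2-hydroxypropanoate (the same structure as 6) | O[C@H](Cc1ccc(OCc2ccccc2)c(OCc2ccccc2)c1)C(=O)OCc1ccccc1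
A6 | direct plan | bis{(2R)-1-(benzyloxy)-3-[3,4-bis(benzyloxy)phenyl]-1-oxopropan-2-yl} (1R,2R,3R,4R)-3,4-bis[3,4-bis(benzyloxy)phenyl]cyclobutane-1,2-dicarboxylate | O=C(O[C@H](Cc1ccc(OCc2ccccc2)c(OCc2ccccc2)c1)C(=O)OCc1ccccc1)[C@H]1[C@H](C(=O)O[C@H](Cc2ccc(OCc3ccccc3)c(OCc3ccccc3)c2)C(=O)OCc2ccccc2)[C@H](c2ccc(OCc3ccccc3)c(OCc3ccccc3)c2)[C@H]1c1ccc(OCc2ccccc2)c(OCc2ccccc2)c1
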